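**Assumption:** commercial (S)-hesperetin of high ee is used; a partly racemised lot would be upgraded by recrystallisation or chiral chromatography before step 1.

## Retrosynthetic overview

1. C6–C1'' bond: aromatic Claisen ([3,3]) rearrangement of a 7-O-(3,7-dimethylocta-1,6-dien-3-yl) ("linalyl") ether; the allylic inversion converts the tertiary ether into the linear geranyl chain at C6.
2. O7–C bond: Pd(0) allylic etherification of the most acidic phenol (7-OH) with methyl linalyl carbonate.
3. C3–OH: Rubottom oxidation of the silyl enol ether of (S)-hesperetin, anti to the C2 aryl group (C2 is bought, C3 is controlled by C2).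
4. Rings: none is built. Both aryl rings, the pyranone ring and the 3'-OH/4'-OMe pattern are bought intact in (S)-hesperetin.
5. Protecting groups: transient TMS only.

## Route

**Step 1**
Reactants: 1, (S)-hesperetin [(2S)-5,7-dihydroxy-2-(3-hydroxy-4-methoxyphenyl)chroman-4-one]
Product: 2, (2S)-2-[4-methoxy-3-(trimethylsilyloxy)phenyl]-4,5,7-tris(trimethylsilyloxy)-2H-chromene (tris-aryl TMS ether and TMS enol ether)
Conditions: TMSOTf (5 equiv), Et3N (7 equiv), CH2Cl2, 0 °C, 1 h; non-aqueous work-up (pentane, filter, evaporate); use crude, cold, in the dark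
Reagents that add atoms: trimethylsilyl triflate, C[Si](C)(C)OS(=O)(=O)C(F)(F)F
Why: Phenol silylation plus soft enolisation (silyl enol ether formation) avoids a free C3 enolate, so no E1cB opening to the chalcone occurs and C2 is untouched.

**Step 2**
Reactants: 2, the per-TMS enol ether
Product: 3, (2R,3R)-3,5,7-trihydroxy-2-(3-hydroxy-4-methoxyphenyl)chroman-4-one (4'-O-methyltaxifolin)
Conditions: DMDO (1.1 equiv, acetone), CH2Cl2, −78 → −30 °C; then citric acid, MeOH/THF, 0 °C → rt
Reagents that add atoms: dimethyldioxirane, CC1(C)OO1 (delivers the C3 oxygen)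
Why: Rubottom oxidation, in which the enol ether is epoxidised on the face anti to the C2 aryl group and collapses to the α-silyloxy ketone, giving the 2,3-trans (2R,3R) ketol after mild acidic desilylation.

**Step 3**
Reactants: 4, (±)-linalool (3,7-dimethylocta-1,6-dien-3-ol; its stereocentre is destroyed later, so racemic material is used)
Product: 5, methyl (3,7-dimethylocta-1,6-dien-3-yl) carbonate (methyl linalyl carbonate)
Conditions: n-BuLi, THF, −78 °C; ClCO2Me, −78 → 0 °C
Reagents that add atoms: methyl chloroformate, COC(=O)Cl
Why: O-acylation of the lithium alkoxide is the standard way to make a tertiary allylic carbonate for Tsuji–Trost chemistry.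

**Step 4**
Reactants: 3, (2R,3R)-4'-O-methyltaxifolin; 5, methyl linalyl carbonate (1.2 equiv)
Product: 6, (2R,3R)-7-[(3,7-dimethylocta-1,6-dien-3-yl)oxy]-3,5-dihydroxy-2-(3-hydroxy-4-methoxyphenyl)chroman-4-one, about 1:1 epimers at the ether carbon
Conditions: Pd(PPh3)4 (3 mol %), THF, 0 °C, about 1 h; filter through silica at once to remove Pd
Reagents that add atoms: none (the C10 unit comes from reactant 5)
Why: Tsuji–Trost O-allylation under neutral conditions, where the methoxide released deprotonates only the most acidic 7-OH and the phenoxide attacks the more substituted π-allyl terminus under kinetic control, as in reverse-prenylation; C2 and C3 are not touched.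

**Step 5**
Reactants: 6, the 7-O-linalyl ether
Product: 7, 4'-O-methyldiplacol [(2R,3R)-6-[(2E)-3,7-dimethylocta-2,6-dienyl]-3,5,7-trihydroxy-2-(3-hydroxy-4-methoxyphenyl)chroman-4-one]
Conditions: degassed toluene, BHT (cat.), 105–110 °C, 2–4 h, Ar; then AgNO3-impregnated silica and RP-18 HPLC
Reagents that add atoms: none
Why: Aromatic Claisen ([3,3]) rearrangement forms C6–C1'' and re-forms the olefin as C2''=C3''; migration to C6 is expected to be favoured by the chelated 5-OH, and the chair transition state with the homoprenyl group equatorial gives E only modestly (estimated about 2:1 over Z), so the target is separated from the neryl and 8-substituted isomers, with C2 and C3 unaffected.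

## Compound list

1 | (S)-hesperetin | COc1ccc([C@H]2Oc3cc(O)cc(O)c3C(=O)C2)cc1O | starting material
2 | (2S)-2-[4-methoxy-3-(trimethylsilyloxy)phenyl]-4,5,7-tris(trimethylsilyloxy)-2H-chromene | COc1ccc([C@H]2Oc3cc(O[Si](C)(C)C)cc(O[Si](C)(C)C)c3C(O[Si](C)(C)C)=C2)cc1O[Si](C)(C)C | intermediate
3 | (2R,3R)-4'-O-methyltaxifolin | COc1ccc([C@H]2Oc3cc(O)cc(O)c3C(=O)[C@@H]2O)cc1O | intermediate
4 | (±)-linalool | C=CC(C)(O)CCC=C(C)C | starting material
5 | methyl (3,7-dimethylocta-1,6-dien-3-yl) carbonate | C=CC(C)(OC(=O)OC)CCC=C(C)C | intermediate
6 | (2R,3R)-7-[(3,7-dimethylocta-1,6-dien-3-yl)oxy]-3,5-dihydroxy-2-(3-hydroxy-4-methoxyphenyl)chroman-4-one (epimers at the ether carbon) | COc1ccc([C@H]2Oc3cc(OC(C)(C=C)CCC=C(C)C)cc(O)c3C(=O)[C@@H]2O)cc1O | intermediate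
7 | 4'-O-methyldiplacol | COc1ccc([C@H]2Oc3cc(O)c(C/C=C(\C)CCC=C(C)C)c(O)c3C(=O)[C@@H]2O)cc1O | target

## Summary

Total steps: 5. Longest linear sequence: 4 (1 → 2 → 3 → 6 → 7).

Three steps most likely to fail:

1. **Step 5 (Claisen).** The E/Z ratio at the new trisubstituted olefin is modest, the C6/C8 ratio is uncertain, and thermal loss of the tertiary allyl group (diene plus recovered 3) can compete. Fallback: give up the O→C transfer and C-alkylate the A ring of 3 directly with (E)-geranyl bromide and base at low temperature. This keeps the E-olefin intact and leaves only a 6/8 separation.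

2. **Steps 1–2 (silyl enol ether / Rubottom).** C2 could erode through ring-opening of the 2H-chromene, DMDO could over-oxidise the electron-rich A ring, and some cis isomer could form. Fallback: buy both stereocentres in (+)-taxifolin, 7-O-alkylate it as in step 4, and introduce the 4'-methyl by partial catechol methylation, separating the 3'-isomer.

3. **Step 4 (Pd etherification).** The linear geranyl/neryl ether, C-allylation of the phloroglucinol ring, or 3'-O-alkylation could compete with the tertiary 7-O-ether. Fallback: make 6 by Cu-catalysed O-propargylation of 3 with the carbonate of dehydrolinalool (3,7-dimethyloct-6-en-1-yn-3-ol), then Lindlar semi-hydrogenation of the alkyne.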